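**Retrosynthetic overview**

1. Target ⇒ bicyclic 3‑methoxy‑1,2‑dioxane lactone. The C3 methyl is added last, by axial methyl transfer from AlMe3 to the cyclic peroxycarbenium ion; this sets C3.
2. 1,2‑Dioxane ring (formed second) ⇒ keto‑butenolide. Ketone + H2O2/MeOH gives a hydroperoxy ketal that closes by intramolecular oxa‑Michael addition; the cis fusion (C7a) follows from C4a.
3. Keto‑butenolide ⇒ (S)‑4‑methylmuconolactone (as acid chloride) + 12‑phenyldodecylzinc bromide (from PhMgBr and 1,12‑dibromododecane), by Negishi acylation.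
4. Butenolide ring (formed first) and C4a ⇒ 4‑methylcatechol. Key step: dearomatising intradiol ring cleavage and enantioselective cycloisomerisation. The six arene carbons become C6, C7, C7a, C4a, C4 and C3, and the arene methyl becomes the 4a‑methyl.

Ring numbering used below (furo[3,2‑c][1,2]dioxine): O1, O2, C3, C4, C4a, O5, C6 (C=O), C7, C7a. The target is (3S,4aS,7aS).

Assumption: benzoate‑induced Pseudomonas putida cells (a culture‑collection strain with the ortho‑cleavage enzymes) are taken as an available biocatalyst and are assumed to give the (4S) lactone known for this species; everything else is catalogue material.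

**Step 1**
Reactants: 1 4‑methylcatechol (4‑methylbenzene‑1,2‑diol)
Product: 3 (S)‑4‑methylmuconolactone (2‑[(2S)‑2‑methyl‑5‑oxo‑2,5‑dihydrofuran‑2‑yl]acetic acid), via 3‑methyl‑cis,cis‑muconic acid 2 (not isolated)
Conditions: benzoate‑induced Pseudomonas putida resting cells (catechol 1,2‑dioxygenase, muconate cycloisomerase), air, potassium phosphate buffer pH 7, 30 °C, slow feed of 1 (≤1 mM) to full conversion; cells removed, pH 2, EtOAc extraction
Reagents that add atoms: dioxygen, O=O
Why: Intradiol dioxygenation by the non‑haem iron enzyme inserts both oxygen atoms of O2 between the two hydroxylated carbons and destroys the aromatic ring, and muconate cycloisomerase then adds the far carboxylate to one face of the methyl‑bearing alkene carbon (enzymatic syn cycloisomerisation, an intramolecular oxa‑Michael lactonisation), which creates the quaternary centre as (S) in a lactone that is a dead‑end metabolite and therefore accumulates.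

**Step 2**
Reactants: 4 phenylmagnesium bromide; 5 1,12‑dibromododecane
Product: 6 (12‑bromododecyl)benzene
Conditions: Fe(acac)3 (5 mol%), TMEDA, 5 (3 equiv), THF, 0 °C, slow addition of 4; excess 5 recovered
Reagents that add atoms: none
Why: Iron‑catalysed Kumada‑type coupling of an aryl Grignard reagent with a primary alkyl bromide, in which the threefold excess of the symmetrical dibromide keeps the coupling to one end; no stereocentre is involved.

**Step 3**
Reactants: 3 (S)‑4‑methylmuconolactone; 6 (12‑bromododecyl)benzene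
Product: 9 (5S)‑5‑methyl‑5‑(2‑oxo‑14‑phenyltetradecyl)furan‑2(5H)‑one, via acid chloride 7 (not isolated), via 12‑phenyldodecylzinc bromide 8 (not isolated)
Conditions: (a) 3, (COCl)2, DMF (cat.), CH2Cl2, 0 °C to rt, evaporate; (b) 6, Zn dust, LiCl, THF, 50 °C; (c) 7 added to 8 (1.3 equiv), Pd(PPh3)4 (3 mol%), THF, 0 °C to rt; neutral work‑up
Reagents that add atoms: none
Why: Negishi acylation, in which the acyl chloride adds to zerovalent palladium and the non‑basic alkylzinc bromide transmetalates and couples at or below room temperature, so the butenolide and the base‑sensitive β‑acyloxy ketone survive and the untouched (S) quaternary centre is carried through.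

**Step 4**
Reactants: 9 (5S)‑5‑methyl‑5‑(2‑oxo‑14‑phenyltetradecyl)furan‑2(5H)‑one
Product: 11 (4aS,7aS)‑3‑methoxy‑4a‑methyl‑3‑(12‑phenyldodecyl)‑3,4,4a,7a‑tetrahydrofuro[3,2‑c][1,2]dioxin‑6(7H)‑one as a mixture of C3 epimers, via hydroperoxy methyl ketal 10 (not isolated)
Conditions: urea·H2O2 (5 equiv), Sc(OTf)3 (10 mol%), MeOH, rt; aqueous work‑up; then Et2NH (1 equiv), CF3CH2OH, rt
Reagents that add atoms: urea–hydrogen peroxide, NC(N)=O.OO; methanol, CO
Why: Scandium‑triflate‑catalysed perketalisation turns the ketone into the hydroperoxy methyl ketal, whose hydroperoxide closes the 1,2‑dioxane by an amine‑promoted 6‑exo‑trig intramolecular oxa‑Michael addition to the butenolide; the peroxide can reach the β‑carbon only from the face that carries the CH2 tether, so the fusion is cis and C7a is set as (S) by the (4aS) centre, while the ketal carbon is a mixture that converges in step 5.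

**Step 5**
Reactants: 11 (4aS,7aS)‑3‑methoxy‑4a‑methyl‑3‑(12‑phenyldodecyl)‑3,4,4a,7a‑tetrahydrofuro[3,2‑c][1,2]dioxin‑6(7H)‑one
Product: 13 plakortolide L ((3S,4aS,7aS)‑3,4a‑dimethyl‑3‑(12‑phenyldodecyl)‑3,4,4a,7a‑tetrahydrofuro[3,2‑c][1,2]dioxin‑6(7H)‑one), via peroxycarbenium triflate 12 (not isolated)
Conditions: AlMe3 (3 equiv), CH2Cl2, −78 °C, then TMSOTf (1.2 equiv), −78 °C; MeOH, then aq. potassium sodium tartrate
Reagents that add atoms: trimethylaluminium, C[Al](C)C
Why: Proposed new method: TMSOTf ionises the peroxyketal to the cyclic peroxycarbenium ion (the ion used in Lewis‑acid‑mediated allylations of 3‑alkoxy‑1,2‑dioxanes) and AlMe3 transfers methyl to it as it does to oxocarbenium ions from methyl ketals; the ion reacts through the half‑chair with the 4a‑methyl pseudoequatorial and the lactone oxygen pseudoaxial, and chair‑like axial attack then comes from the face of the lactone oxygen, trans to the 4a‑methyl (the other face would need a 1,3‑diaxial methyl/methyl contact), which gives (3S).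

**Compound list**

1 | 4‑methylcatechol (4‑methylbenzene‑1,2‑diol) | Cc1ccc(O)c(O)c1 | starting material
2 | 3‑methyl‑cis,cis‑muconic acid ((2Z,4Z)‑3‑methylhexa‑2,4‑dienedioic acid; not isolated) | OC(=O)/C=C(C)\C=C/C(=O)O | intermediate
3 | (S)‑4‑methylmuconolactone (2‑[(2S)‑2‑methyl‑5‑oxo‑2,5‑dihydrofuran‑2‑yl]acetic acid) | OC(=O)C[C@]1(C)OC(=O)C=C1 | intermediate
4 | phenylmagnesium bromide | Br[Mg]c1ccccc1 | starting material
5 | 1,12‑dibromododecane | BrCCCCCCCCCCCCBr | starting material
6 | (12‑bromododecyl)benzene | BrCCCCCCCCCCCCc1ccccc1 | intermediate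
7 | 2‑[(2S)‑2‑methyl‑5‑oxo‑2,5‑dihydrofuran‑2‑yl]acetyl chloride (not isolated) | ClC(=O)C[C@]1(C)OC(=O)C=C1 | intermediate
8 | 12‑phenyldodecylzinc bromide (not isolated) | Br[Zn]CCCCCCCCCCCCc1ccccc1 | intermediate
9 | (5S)‑5‑methyl‑5‑(2‑oxo‑14‑phenyltetradecyl)furan‑2(5H)‑one | O=C(CCCCCCCCCCCCc1ccccc1)C[C@]1(C)OC(=O)C=C1 | intermediate
10 | (5S)‑5‑(2‑hydroperoxy‑2‑methoxy‑14‑phenyltetradecyl)‑5‑methylfuran‑2(5H)‑one (both epimers at the ketal carbon; not isolated) | COC(OO)(CCCCCCCCCCCCc1ccccc1)C[C@]1(C)OC(=O)C=C1 | intermediate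
11 | (4aS,7aS)‑3‑methoxy‑4a‑methyl‑3‑(12‑phenyldodecyl)‑3,4,4a,7a‑tetrahydrofuro[3,2‑c][1,2]dioxin‑6(7H)‑one (C3 epimers) | COC1(CCCCCCCCCCCCc2ccccc2)C[C@]2(C)OC(=O)C[C@@H]2OO1 | intermediate
12 | (4aS,7aS) bicyclic peroxycarbenium ion (C3=O2 oxonium of the same ring system, 12‑phenyldodecyl on C3) as its triflate (not isolated) | C=1(CCCCCCCCCCCCc3ccccc3)C[C@]2(C)OC(=O)C[C@@H]2O[O+]=1.[O-]S(=O)(=O)C(F)(F)F | intermediate
13 | plakortolide L ((3S,4aS,7aS)‑3,4a‑dimethyl‑3‑(12‑phenyldodecyl)‑3,4,4a,7a‑tetrahydrofuro[3,2‑c][1,2]dioxin‑6(7H)‑one) | C[C@]1(CCCCCCCCCCCCc2ccccc2)C[C@]2(C)OC(=O)C[C@@H]2OO1 | target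

**Step count**

Total: 5 steps. Longest linear sequence: 4 steps (steps 1, 3, 4, 5 from 4‑methylcatechol); step 2 makes the side chain.

**Steps most likely to fail, with fallbacks**

Step 5 (the peroxide may be reduced by AlMe3, or the facial selectivity may be low). The fallback sets out from 9 and comes back at 13 by the hydroperoxysilylation route. Takai–Lombardo methylenation (Zn, CH2Br2, TiCl4, THF/CH2Cl2, 0 °C; non‑basic, so the β‑acyloxy ketone does not eliminate) gives the alkene (5S)‑5‑methyl‑5‑(2‑methylidene‑14‑phenyltetradecyl)furan‑2(5H)‑one F1. Mukaiyama–Isayama hydroperoxysilylation (Co(thd)2 cat., O2, Et3SiH, ClCH2CH2Cl, rt) gives the tertiary silyl peroxide (5S)‑5‑methyl‑5‑[2‑methyl‑14‑phenyl‑2‑(triethylsilylperoxy)tetradecyl]furan‑2(5H)‑one F2 as both epimers at the new centre. TBAF in THF frees the hydroperoxide (5S)‑5‑(2‑hydroperoxy‑2‑methyl‑14‑phenyltetradecyl)‑5‑methylfuran‑2(5H)‑one F3, which cyclises in the same flask by oxa‑Michael addition to 13 and its (3R,4aS,7aS) epimer F4; the two are separated by HPLC. Control at C3 is lost, but every operation is standard for this lactone–dioxane family.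

Step 4 (the mixed ketal may form poorly, or the amine step may give side reactions). The fallback sets out from 9 and comes back at 12. Urea–hydrogen peroxide and Sc(OTf)3 in MeCN without methanol give the hydroperoxy hemiketal (5S)‑5‑(2‑hydroperoxy‑2‑hydroxy‑14‑phenyltetradecyl)‑5‑methylfuran‑2(5H)‑one F5. With catalytic Et3N in CF3CH2OH it closes to the ring tautomer, the 1,2‑dioxan‑3‑ol (4aS,7aS)‑3‑hydroxy‑4a‑methyl‑3‑(12‑phenyldodecyl)‑3,4,4a,7a‑tetrahydrofuro[3,2‑c][1,2]dioxin‑6(7H)‑one F6. Ac2O/pyridine/DMAP gives the 3‑acetate (4aS,7aS)‑4a‑methyl‑6‑oxo‑3‑(12‑phenyldodecyl)hexahydrofuro[3,2‑c][1,2]dioxin‑3‑yl acetate F7. Acetate leaves more readily than methoxide under TMSOTf, which gives ion 12, and methyl transfer as in step 5 gives 13.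

Step 1 (biocatalyst supply, substrate toxicity, incomplete cycloisomerisation lowering the ee). The fallback sets out from 1 and comes back at 3 by chemical ring cleavage and resolution. Peracetic acid in acetic acid at rt cleaves 1 to 2, which lactonises in the acidic medium to racemic 2‑(2‑methyl‑5‑oxo‑2,5‑dihydrofuran‑2‑yl)acetic acid F8. Crystallisation with one enantiomer of 1‑phenylethylamine from ethanol gives the 1‑phenylethylammonium salt of the (S)‑acid F9; the amine enantiomer that makes this salt the less soluble is chosen by trial. Aqueous HCl/EtOAc releases 3. This costs one step and half the material but needs no biocatalyst, and the racemate serves as the reference for the enantiomeric purity of 3.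

**Further compounds**

F1 | step 5 | (5S)‑5‑methyl‑5‑(2‑methylidene‑14‑phenyltetradecyl)furan‑2(5H)‑one | C=C(CCCCCCCCCCCCc1ccccc1)C[C@]1(C)OC(=O)C=C1
F2 | step 5 | (5S)‑5‑methyl‑5‑[2‑methyl‑14‑phenyl‑2‑(triethylsilylperoxy)tetradecyl]furan‑2(5H)‑one (both epimers at the peroxide carbon) | CC[Si](CC)(CC)OOC(C)(CCCCCCCCCCCCc1ccccc1)C[C@]1(C)OC(=O)C=C1
F3 | step 5 | (5S)‑5‑(2‑hydroperoxy‑2‑methyl‑14‑phenyltetradecyl)‑5‑methylfuran‑2(5H)‑one (both epimers at the peroxide carbon) | OOC(C)(CCCCCCCCCCCCc1ccccc1)C[C@]1(C)OC(=O)C=C1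
F4 | step 5 | (3R,4aS,7aS)‑3,4a‑dimethyl‑3‑(12‑phenyldodecyl)‑3,4,4a,7a‑tetrahydrofuro[3,2‑c][1,2]dioxin‑6(7H)‑one (C3 epimer of 13) | C[C@@]1(CCCCCCCCCCCCc2ccccc2)C[C@]2(C)OC(=O)C[C@@H]2OO1
F5 | step 4 | (5S)‑5‑(2‑hydroperoxy‑2‑hydroxy‑14‑phenyltetradecyl)‑5‑methylfuran‑2(5H)‑one (both epimers at the hemiketal carbon) | OC(OO)(CCCCCCCCCCCCc1ccccc1)C[C@]1(C)OC(=O)C=C1
F6 | step 4 | (4aS,7aS)‑3‑hydroxy‑4a‑methyl‑3‑(12‑phenyldodecyl)‑3,4,4a,7a‑tetrahydrofuro[3,2‑c][1,2]dioxin‑6(7H)‑one (C3 epimers) | OC1(CCCCCCCCCCCCc2ccccc2)C[C@]2(C)OC(=O)C[C@@H]2OO1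
F7 | step 4 | (4aS,7aS)‑4a‑methyl‑6‑oxo‑3‑(12‑phenyldodecyl)hexahydrofuro[3,2‑c][1,2]dioxin‑3‑yl acetate (C3 epimers) | CC(=O)OC1(CCCCCCCCCCCCc2ccccc2)C[C@]2(C)OC(=O)C[C@@H]2OO1
F8 | step 1 | racemic 2‑(2‑methyl‑5‑oxo‑2,5‑dihydrofuran‑2‑yl)acetic acid | OC(=O)CC1(C)OC(=O)C=C1
F9 | step 1 | 1‑phenylethylammonium 2‑[(2S)‑2‑methyl‑5‑oxo‑2,5‑dihydrofuran‑2‑yl]acetate (single amine enantiomer, its stereocentre left unspecified in the SMILES) | CC([NH3+])c1ccccc1.[O-]C(=O)C[C@]1(C)OC(=O)C=C1
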